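**Plan**

1. Ring numbering: C1 (CH carrying the C7H2–O–coumarin arm), C2(CH3)=C3H, C4H2, C5 (CH–O-acyl), C6 (C(CH3)2). Retrosynthetic cuts, in order: the isovalerate C5O–acyl bond, the C5–H bond (alcohol back to ketone), the C7–O aryl ether, the ring bond C4–C5, the two C6–CH3 bonds, and C1–C2.
2. Enabling feature: C5 bears oxygen and is bonded to the allylic methylene C4, while C5–C6–C1–C7–O is a 3,3-dimethyl-γ-butyrolactone in disguise with C5 as its carbonyl carbon. C4–C5 is therefore an allyl–acyl bond that an allylmetal at C4 can make by attacking the lactone carbonyl.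
3. Forward: a (Z)-alkenylboronate is joined to furan-2(5H)-one (C1–C2), C6 is dimethylated, and the allylic bromide is unmasked. SmI2 then closes the cyclohexene, the only ring made, at C4–C5 and in the same event opens the lactone, so C7–OH appears as the sole hydroxyl and no diol has to be differentiated.
4. The chain is finished by aryl ether formation at C7, ketone reduction at C5 and acylation; the coumarin arrives intact.
5. Stereochemistry: C1 comes from the rhodium/(R)-BINAP conjugate addition. C5 comes from an (S)-oxazaborolidine-controlled ketone reduction that coincides with hydride attack anti to the C7 arm. The C2=C3 geometry comes from the (Z)-iodide and is then locked in the ring.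

Key step: step 7

Assumption: (Z)-3-iodobut-2-en-1-ol is taken as a catalogue compound; it is otherwise one step from but-2-yn-1-ol (NaAlH2(OCH2CH2OMe)2, then I2).

**Route**

Step 1
Reactants: 1 (Z)-3-iodobut-2-en-1-ol
Product: 2 tert-butyl{[(2Z)-3-iodobut-2-en-1-yl]oxy}dimethylsilane
Conditions: TBSCl, imidazole, CH2Cl2, 0 °C to rt
Reagents that add atoms: tert-butyl(chloro)dimethylsilane, CC(C)(C)[Si](C)(C)Cl
Why: Imidazole-promoted silyl ether formation masks the primary allylic hydroxyl for the later enolate chemistry and leaves the alkenyl iodide untouched.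

Step 2
Reactants: 2 tert-butyl{[(2Z)-3-iodobut-2-en-1-yl]oxy}dimethylsilane
Product: 3 tert-butyldimethyl{[(2E)-3-(4,4,5,5-tetramethyl-1,3,2-dioxaborolan-2-yl)but-2-en-1-yl]oxy}silane (boron cis to the CH2OSi group; the descriptor changes only because boron ranks below methyl)
Conditions: B2pin2, PdCl2(PPh3)2 (3 mol %), PPh3, KOPh, toluene, 50 °C
Reagents that add atoms: bis(pinacolato)diboron, CC1(C)OB(OC1(C)C)B1OC(C)(C)C(C)(C)O1
Why: Miyaura borylation of an alkenyl iodide proceeds with retention of the double-bond geometry, and phenoxide as base holds back Suzuki homocoupling.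

Step 3
Reactants: 3 tert-butyldimethyl{[(2E)-3-(4,4,5,5-tetramethyl-1,3,2-dioxaborolan-2-yl)but-2-en-1-yl]oxy}silane; 4 furan-2(5H)-one
Product: 5 (4R)-4-[(2Z)-4-{[tert-butyl(dimethyl)silyl]oxy}but-2-en-2-yl]oxolan-2-one
Conditions: [RhCl(C2H4)2]2 (2.5 mol %), (R)-BINAP (6 mol %), aq KOH (0.3 equiv), 1,4-dioxane/H2O 10:1, 50 °C; 3 in 1.5-fold excess
Reagents that add atoms: none
Why: Hayashi–Miyaura asymmetric conjugate addition, in which the (R)-BINAP-bound alkenylrhodium inserts the cyclic enoate on one face and the oxa-π-allyl rhodium is protonated by water; by the facial preference established for this catalyst family with five- and six-membered enones and lactones, the (R)-ligand should set the 4R centre, the future C1.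

Step 4
Reactants: 5 (4R)-4-[(2Z)-4-{[tert-butyl(dimethyl)silyl]oxy}but-2-en-2-yl]oxolan-2-one
Product: 7 (4S)-4-[(2Z)-4-{[tert-butyl(dimethyl)silyl]oxy}but-2-en-2-yl]-3,3-dimethyloxolan-2-one, via 3-methyl lactone 6 (not isolated)
Conditions: LiN(iPr)2 (1.05 equiv), THF, –78 °C, then MeI (1.05 equiv); re-cool, LiN(iPr)2 (1.3 equiv), then MeI (3 equiv), –78 to 0 °C
Reagents that add atoms: iodomethane, CI
Why: Two consecutive lactone enolate alkylations at C3: the first methyl enters trans to the C4 substituent and the second enolisation erases that centre while building the quaternary carbon (the future C6); C4 is β to the carbonyl and cannot epimerise (its descriptor changes from R to S only through the priority rules).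

Step 5
Reactants: 7 (4S)-4-[(2Z)-4-{[tert-butyl(dimethyl)silyl]oxy}but-2-en-2-yl]-3,3-dimethyloxolan-2-one
Product: 8 (4S)-4-[(2Z)-4-hydroxybut-2-en-2-yl]-3,3-dimethyloxolan-2-one
Conditions: HF·pyridine, THF/pyridine, 0 °C to rt
Reagents that add atoms: none
Why: Fluoride-mediated desilylation frees the allylic alcohol under buffered, non-basic conditions that should leave the lactone and the alkene geometry untouched.

Step 6
Reactants: 8 (4S)-4-[(2Z)-4-hydroxybut-2-en-2-yl]-3,3-dimethyloxolan-2-one
Product: 9 (4S)-4-[(2Z)-4-bromobut-2-en-2-yl]-3,3-dimethyloxolan-2-one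
Conditions: CBr4, PPh3, CH2Cl2, 0 °C; used without storage
Reagents that add atoms: carbon tetrabromide, BrC(Br)(Br)Br
Why: Appel reaction: bromide displaces the alkoxyphosphonium ion at the primary allylic carbon by SN2 under neutral conditions, so the bromide should form without allylic transposition.

Step 7
Reactants: 9 (4S)-4-[(2Z)-4-bromobut-2-en-2-yl]-3,3-dimethyloxolan-2-one
Product: 12 (5S)-5-(hydroxymethyl)-4,6,6-trimethylcyclohex-3-en-1-one, via allylsamarium 10 (not isolated), via samarium hemiketalate 11 (not isolated)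
Conditions: SmI2 (2.2 equiv, 0.1 M in THF), slow addition of 9 (final 0.01 M), 0 °C; then aq NH4Cl
Reagents that add atoms: none
Why: Two single-electron transfers from divalent samarium cleave the allylic C–Br bond and give the trivalent allylsamarium 10, which adds through its unsubstituted terminus C4 to the lactone carbonyl C5; the closest known reaction type is the SmI2-promoted intramolecular Barbier-type nucleophilic acyl substitution of halo-esters and halo-lactones, here run with an allylic bromide. The cyclohexene closes by 6-exo-trig attack on the C5=O bond and gives the bridged hemiketalate 11, whose tetrahedral carbon cannot accept a second nucleophile and whose opening on work-up delivers the ketone and sets C7–OH free as the only hydroxyl of 12. No stereocenter is created (C5 becomes trigonal), and C1 is not at risk because it is β to the new ketone and the lactone carbonyl has no α-hydrogen for the basic organometallic to remove. The step needs bonding at C4 and not at C2: bonding at C2 would build a cyclobutane with two adjacent quaternary carbons, so only the C4 mode is geometrically open, and because allylsamarium species interconvert their terminal geometries, material that loses the Z arrangement is funnelled back to the form that can cyclise. It also needs ring closure to outrun Wurtz-type coupling, which slow addition of 9 to excess SmI2 at high dilution should secure, each molecule carrying a single nucleophile for its own carbonyl.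

Step 8
Reactants: 12 (5S)-5-(hydroxymethyl)-4,6,6-trimethylcyclohex-3-en-1-one; 13 7-hydroxy-2H-chromen-2-one (umbelliferone)
Product: 14 7-{[(1S)-2,6,6-trimethyl-5-oxocyclohex-2-en-1-yl]methoxy}-2H-chromen-2-one
Conditions: PPh3, DIAD, THF, 0 °C to rt
Reagents that add atoms: none
Why: Mitsunobu etherification: the only hydroxyl of 12 (the open hydroxy ketone, in equilibrium with a bicyclic hemiketal) is activated as an alkoxyphosphonium ion and displaced at primary C7 by the acidic phenol of 13; no stereocenter is involved and the near-neutral medium should leave the β,γ-unsaturated ketone unconjugated.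

Step 9
Reactants: 14 7-{[(1S)-2,6,6-trimethyl-5-oxocyclohex-2-en-1-yl]methoxy}-2H-chromen-2-one
Product: 15 7-{[(1S,5R)-5-hydroxy-2,6,6-trimethylcyclohex-2-en-1-yl]methoxy}-2H-chromen-2-one
Conditions: (S)-Me-CBS oxazaborolidine [(3aS)-1-methyl-3,3-diphenyltetrahydro-1H,3H-pyrrolo[1,2-c][1,3,2]oxazaborole] (0.3 equiv), catecholborane (1.8 equiv), toluene, –78 to –40 °C; then MeOH, aq NaOH
Reagents that add atoms: none
Why: Corey–Bakshi–Shibata reduction: the (S)-oxazaborolidine binds the ketone with quaternary C6 as the large flank and the C4 methylene as the small one and delivers hydride to the face that gives 5R, the same face (anti to the C7 arm) that substrate control favours, so the C5 oxygen should end cis to the C7 arm; catecholborane at low temperature should leave the coumarin and the trisubstituted alkene alone.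

Step 10
Reactants: 15 7-{[(1S,5R)-5-hydroxy-2,6,6-trimethylcyclohex-2-en-1-yl]methoxy}-2H-chromen-2-one; 16 3-methylbutanoyl chloride (isovaleryl chloride)
Product: 17 (1R,5S)-4,6,6-trimethyl-5-{[(2-oxo-2H-chromen-7-yl)oxy]methyl}cyclohex-3-en-1-yl 3-methylbutanoate (CNP0266015.1)
Conditions: DMAP, pyridine, CH2Cl2, 0 °C to rt
Reagents that add atoms: none
Why: Nucleophilic-catalysed acylation (acylpyridinium from DMAP) esterifies the hindered secondary hydroxyl with retention at C5 and gives the target.

**Compound list**

1 | (Z)-3-iodobut-2-en-1-ol | C/C(I)=C/CO | starting material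
2 | tert-butyl{[(2Z)-3-iodobut-2-en-1-yl]oxy}dimethylsilane | C/C(I)=C/CO[Si](C)(C)C(C)(C)C | intermediate
3 | tert-butyldimethyl{[(2E)-3-(4,4,5,5-tetramethyl-1,3,2-dioxaborolan-2-yl)but-2-en-1-yl]oxy}silane | C/C(B1OC(C)(C)C(C)(C)O1)=C/CO[Si](C)(C)C(C)(C)C | intermediate
4 | furan-2(5H)-one | O=C1OCC=C1 | starting material
5 | (4R)-4-[(2Z)-4-{[tert-butyl(dimethyl)silyl]oxy}but-2-en-2-yl]oxolan-2-one | O=C1C[C@H](/C(C)=C\CO[Si](C)(C)C(C)(C)C)CO1 | intermediate
6 | (3S,4R)-4-[(2Z)-4-{[tert-butyl(dimethyl)silyl]oxy}but-2-en-2-yl]-3-methyloxolan-2-one (trans epimer, not isolated) | O=C1OC[C@@H](/C(C)=C\CO[Si](C)(C)C(C)(C)C)[C@@H]1C | intermediate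
7 | (4S)-4-[(2Z)-4-{[tert-butyl(dimethyl)silyl]oxy}but-2-en-2-yl]-3,3-dimethyloxolan-2-one | O=C1OC[C@@H](/C(C)=C\CO[Si](C)(C)C(C)(C)C)C1(C)C | intermediate
8 | (4S)-4-[(2Z)-4-hydroxybut-2-en-2-yl]-3,3-dimethyloxolan-2-one | O=C1OC[C@@H](/C(C)=C\CO)C1(C)C | intermediate
9 | (4S)-4-[(2Z)-4-bromobut-2-en-2-yl]-3,3-dimethyloxolan-2-one | O=C1OC[C@@H](/C(C)=C\CBr)C1(C)C | intermediate
10 | {(2Z)-3-[(3S)-4,4-dimethyl-5-oxooxolan-3-yl]but-2-en-1-yl}diiodosamarium (not isolated) | O=C1OC[C@@H](/C(C)=C\C[Sm](I)I)C1(C)C | intermediate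
11 | diiodo{[(1S,5S)-2,8,8-trimethyl-6-oxabicyclo[3.2.1]oct-2-en-5-yl]oxy}samarium (not isolated) | CC1=CC[C@@]2(O[Sm](I)I)OC[C@@H]1C2(C)C | intermediate
12 | (5S)-5-(hydroxymethyl)-4,6,6-trimethylcyclohex-3-en-1-one | CC1=CCC(=O)C(C)(C)[C@H]1CO | intermediate
13 | 7-hydroxy-2H-chromen-2-one (umbelliferone) | O=c1ccc2ccc(O)cc2o1 | starting material
14 | 7-{[(1S)-2,6,6-trimethyl-5-oxocyclohex-2-en-1-yl]methoxy}-2H-chromen-2-one | CC1=CCC(=O)C(C)(C)[C@H]1COc1ccc2ccc(=O)oc2c1 | intermediate
15 | 7-{[(1S,5R)-5-hydroxy-2,6,6-trimethylcyclohex-2-en-1-yl]methoxy}-2H-chromen-2-one | CC1=CC[C@@H](O)C(C)(C)[C@H]1COc1ccc2ccc(=O)oc2c1 | intermediate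
16 | 3-methylbutanoyl chloride (isovaleryl chloride) | CC(C)CC(Cl)=O | starting material
17 | (1R,5S)-4,6,6-trimethyl-5-{[(2-oxo-2H-chromen-7-yl)oxy]methyl}cyclohex-3-en-1-yl 3-methylbutanoate | CC1=CC[C@@H](OC(=O)CC(C)C)C(C)(C)[C@H]1COc1ccc2ccc(=O)oc2c1 | target

**Step count**

Total: 10 steps. Longest linear sequence: 10 steps (1 to 17); compounds 4, 13 and 16 enter as purchased materials.

**Steps most likely to fail**

Step 7. The allylsamarium may couple with unreacted bromide or be protonated faster than it attacks the hindered lactone carbonyl, or the trisubstituted double bond may slip into conjugation while the hemiketalate opens. The fallback sets out from 4 and returns at 12; it makes the C4–C5 bond intermolecularly and closes the ring at C2=C3 by metathesis. Rhodium/(R)-BINAP addition of 4,4,5,5-tetramethyl-2-(prop-1-en-2-yl)-1,3,2-dioxaborolane to 4 under the conditions of step 3 should give (4R)-4-(prop-1-en-2-yl)oxolan-2-one F1. Methylation with LiN(iPr)2/MeI gives (3S,4R)-3-methyl-4-(prop-1-en-2-yl)oxolan-2-one F2, and a second cycle gives (4S)-3,3-dimethyl-4-(prop-1-en-2-yl)oxolan-2-one F3. CH2=CHCH2MgBr (1.05 equiv, THF, –78 °C) adds once to the lactone carbonyl, the magnesium hemiketalate being stable in the cold, and after aqueous work-up gives (6S)-6-(hydroxymethyl)-5,5,7-trimethylocta-1,7-dien-4-one F4 (together with its cyclic hemiketal form). Ring-closing metathesis with second-generation Grubbs catalyst (CH2Cl2, 40 °C) then forms the C2=C3 bond and delivers 12.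

Step 3. Protodeboronation of the hindered trisubstituted alkenylboronate may outrun transmetalation and insertion, and facial selectivity may be eroded with so encumbered an alkenyl group. The fallback sets out from 2 and returns at 5 under auxiliary control. Iodine–magnesium exchange (iPrMgCl·LiCl, THF, 0 °C to rt) converts 2 into chloro[(2Z)-4-{[tert-butyl(dimethyl)silyl]oxy}but-2-en-2-yl]magnesium F5. With CuBr·SMe2 (10 mol %) at –78 °C this adds to the known auxiliary butenolide (5S)-5-{[(1S,2R,5S)-5-methyl-2-(propan-2-yl)cyclohexyl]oxy}furan-2(5H)-one anti to the acetal oxygen and should give (4R,5S)-4-[(2Z)-4-{[tert-butyl(dimethyl)silyl]oxy}but-2-en-2-yl]-5-{[(1S,2R,5S)-5-methyl-2-(propan-2-yl)cyclohexyl]oxy}oxolan-2-one F6. LiAlH4 (THF, 0 °C) removes the auxiliary as menthol and gives (2R)-2-[(2Z)-4-{[tert-butyl(dimethyl)silyl]oxy}but-2-en-2-yl]butane-1,4-diol F7. TEMPO/PhI(OAc)2 (CH2Cl2, rt) oxidises the unbranched hydroxyethyl terminus first and the resulting lactol on to the lactone, which returns 5.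

Step 8. Substitution at the β-branched C7, next to the quaternary centre, may be slow enough for the alkoxyphosphonium intermediate to be consumed by hydrazide N-alkylation or elimination. The fallback sets out from 12 and returns at 14; it forms the aryl–oxygen bond instead of the alkyl–oxygen bond. Potassium trifluoro(2-oxo-2H-chromen-7-yl)borate F8, made from the commercial pinacol boronate with KHF2, is coupled with 12 under Chan–Lam–Batey conditions (Cu(OAc)2 10 mol %, DMAP, 4 Å molecular sieves, O2, CH2Cl2, rt), which requires no displacement at C7.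

**Further compounds**

F1 | step 7 | (4R)-4-(prop-1-en-2-yl)oxolan-2-one | O=C1C[C@H](C(C)=C)CO1
F2 | step 7 | (3S,4R)-3-methyl-4-(prop-1-en-2-yl)oxolan-2-one | O=C1OC[C@@H](C(C)=C)[C@@H]1C
F3 | step 7 | (4S)-3,3-dimethyl-4-(prop-1-en-2-yl)oxolan-2-one | O=C1OC[C@@H](C(C)=C)C1(C)C
F4 | step 7 | (6S)-6-(hydroxymethyl)-5,5,7-trimethylocta-1,7-dien-4-one | C=CCC(=O)C(C)(C)[C@@H](CO)C(C)=C
F5 | step 3 | chloro[(2Z)-4-{[tert-butyl(dimethyl)silyl]oxy}but-2-en-2-yl]magnesium | C/C([Mg]Cl)=C/CO[Si](C)(C)C(C)(C)C
F6 | step 3 | (4R,5S)-4-[(2Z)-4-{[tert-butyl(dimethyl)silyl]oxy}but-2-en-2-yl]-5-{[(1S,2R,5S)-5-methyl-2-(propan-2-yl)cyclohexyl]oxy}oxolan-2-one | O=C1C[C@H](/C(C)=C\CO[Si](C)(C)C(C)(C)C)[C@@H](O[C@H]2C[C@@H](C)CC[C@@H]2C(C)C)O1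
F7 | step 3 | (2R)-2-[(2Z)-4-{[tert-butyl(dimethyl)silyl]oxy}but-2-en-2-yl]butane-1,4-diol | OCC[C@H](/C(C)=C\CO[Si](C)(C)C(C)(C)C)CO
F8 | step 8 | potassium trifluoro(2-oxo-2H-chromen-7-yl)borate | [K+].F[B-](F)(F)c1ccc2ccc(=O)oc2c1
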